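**Retrosynthetic overview**
1. Halimane numbering is used. Ring A is C1–C5 plus C10 and ring B is C5–C10. C4 carries C18 (CO2Me) and C19 (Me), C8 carries C17, C9 carries C20, and the side chain is C11–C16.
2. The target comes from its 14,15-acetonide by hydrolysis and diacetylation. Ring B is then opened at C6–C7, which leads back to a monocyclic ring A primary iodide (C6) with an isopropenyl group on C9. One reductive radical operation closes ring B and sets C8.
3. The enabling feature lies in ring B. C8 bears the methyl C17 and sits next to the all-carbon quaternary C9, while C6 is a plain CH2 on C5, homoallylic to the ring A double bond C1=C10. C7–C8–C17 can therefore be carried as an isopropenyl group whose inner carbon is blocked, so a C6 radical can only close 6-endo.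
4. Ring A, including C4, C5 and C1=C10, comes from a 6-alkenyl δ-lactone (C18–O–C1) by ring-contracting Ireland–Claisen rearrangement. The lactone comes from a Z vinyl iodide (C10) and a C1–C4 Weinreb amide.
5. C9 comes from an enantioselective Michael addition. C13 and C14 come from asymmetric epoxidation followed by Payne opening. Ring A is formed first and ring B second.

Key step: step 18

Remark 1 (assumption): the sense of induction in step 1 is taken to give (S)-3 with the (S)-BINAP complex. If it is the opposite, the (R)-BINAP complex is used.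
Remark 2 (shorthand): G(TES) = (3S,6S)-6-[(R)-2,2-dimethyl-1,3-dioxolan-4-yl]-2,3-dimethyl-6-(triethylsilyloxy)hept-1-en-3-yl. G(OH) is the same group with a free 6-hydroxyl. Both contain C7–C9, C11–C17 and C20.

**Step 1**
Reactants: 1 tert-butyl 2-methyl-3-oxobutanoate; 2 but-3-en-2-one
Product: 3 tert-butyl (S)-2-acetyl-2-methyl-5-oxohexanoate
Conditions: [Pd((S)-BINAP)(H2O)2](OTf)2 (5 mol %; BINAP = 2,2'-bis(diphenylphosphino)-1,1'-binaphthyl), THF, −20 °C
Reagents that add atoms: none
Why: Catalytic enantioselective Michael addition, in which the chiral divalent palladium enolate of 1 has one face covered by the ligand and adds to 2, setting the quaternary C9 (S).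

**Step 2**
Reactants: 3 tert-butyl (S)-2-acetyl-2-methyl-5-oxohexanoate
Product: 4 1-tert-butyl 7-ethyl (2S,5E)-2-acetyl-2,5-dimethylhept-5-enedioate
Conditions: (EtO)2P(O)CH2CO2Et, NaH, THF, 0 °C
Reagents that add atoms: triethyl phosphonoacetate CCOC(=O)CP(=O)(OCC)OCC
Why: Horner–Wadsworth–Emmons olefination, in which the weakly basic stabilised anion reaches only the open methyl ketone (C13) and not the ketone next to quaternary C9, giving mainly the E enoate with the minor Z isomer removed by chromatography.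

**Step 3**
Reactants: 4 1-tert-butyl 7-ethyl (2S,5E)-2-acetyl-2,5-dimethylhept-5-enedioate
Product: 5 1-tert-butyl 7-ethyl (2S,5E)-2,5-dimethyl-2-(prop-1-en-2-yl)hept-5-enedioate
Conditions: Ph3PCH3Br, KOt-Bu, THF, 0 °C to rt
Reagents that add atoms: methyltriphenylphosphonium bromide C[P+](c1ccccc1)(c1ccccc1)c1ccccc1.[Br-]
Why: Wittig methylenation turns the remaining acetyl group into the isopropenyl group (C7=C8, C17), and C9 carries no hydrogen so it cannot epimerise.

**Step 4**
Reactants: 5 1-tert-butyl 7-ethyl (2S,5E)-2,5-dimethyl-2-(prop-1-en-2-yl)hept-5-enedioate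
Product: 6 (2E,6S)-6-(hydroxymethyl)-3,6,7-trimethylocta-2,7-dien-1-ol
Conditions: i-Bu2AlH (6 equiv), CH2Cl2, −78 °C to 0 °C; aq. Rochelle salt
Reagents that add atoms: none
Why: Hydride reduction of both esters, in which i-Bu2AlH attacks the enoate 1,2 so that the E double bond is kept.

**Step 5**
Reactants: 6 (2E,6S)-6-(hydroxymethyl)-3,6,7-trimethylocta-2,7-dien-1-ol
Product: 7 (S)-2-{2-[(2S,3S)-3-(hydroxymethyl)-2-methyloxiran-2-yl]ethyl}-2,3-dimethylbut-3-en-1-ol
Conditions: Ti(Oi-Pr)4 (10 mol %), diethyl L-(+)-tartrate (12 mol %), t-BuOOH, 4 Å MS, CH2Cl2, −20 °C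
Reagents that add atoms: tert-butyl hydroperoxide CC(C)(C)OO
Why: Sharpless asymmetric epoxidation, in which only the allylic alcohol is activated on titanium so the isopropenyl group stays, and the L-(+)-tartrate sets 13S,14S in the same sense as for geraniol.

**Step 6**
Reactants: 7 (S)-2-{2-[(2S,3S)-3-(hydroxymethyl)-2-methyloxiran-2-yl]ethyl}-2,3-dimethylbut-3-en-1-ol
Product: 9 (2R,3S,6S)-6-(hydroxymethyl)-3,6,7-trimethyloct-7-ene-1,2,3-triol, via terminal epoxide 8 (not isolated)
Conditions: 0.5 M aq. NaOH, t-BuOH, 75 °C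
Reagents that add atoms: water O
Why: Payne rearrangement and opening, in which the C15 alkoxide inverts C14 to give 8 and hydroxide opens 8 at C15, while direct hydroxide attack at C14 gives the same triol, so C13–O is kept (S) and C14 is inverted to R.

**Step 7**
Reactants: 9 (2R,3S,6S)-6-(hydroxymethyl)-3,6,7-trimethyloct-7-ene-1,2,3-triol
Product: 10 (S)-2-{(S)-3-[(R)-2,2-dimethyl-1,3-dioxolan-4-yl]-3-hydroxybutyl}-2,3-dimethylbut-3-en-1-ol
Conditions: 2,2-dimethoxypropane, pyridinium p-toluenesulfonate (cat.), CH2Cl2, 0 °C to rt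
Reagents that add atoms: 2,2-dimethoxypropane COC(C)(C)OC
Why: Acetonide formation takes the terminal 14,15-diol as a five-membered ring, since the tertiary C13 hydroxyl is a poor partner and the remote C10 hydroxyl has no neighbour.

**Step 8**
Reactants: 10 (S)-2-{(S)-3-[(R)-2,2-dimethyl-1,3-dioxolan-4-yl]-3-hydroxybutyl}-2,3-dimethylbut-3-en-1-ol
Product: 11 (S)-2-{(S)-3-[(R)-2,2-dimethyl-1,3-dioxolan-4-yl]-3-hydroxybutyl}-2,3-dimethylbut-3-enal
Conditions: Dess–Martin periodinane, CH2Cl2, rt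
Reagents that add atoms: none
Why: Dess–Martin oxidation of the only oxidisable alcohol gives an aldehyde (C10) with no α-hydrogen, so C9 is safe.

**Step 9**
Reactants: 11 (S)-2-{(S)-3-[(R)-2,2-dimethyl-1,3-dioxolan-4-yl]-3-hydroxybutyl}-2,3-dimethylbut-3-enal
Product: 12 (2S,5S)-2-[(R)-2,2-dimethyl-1,3-dioxolan-4-yl]-5-ethynyl-5,6-dimethylhept-6-en-2-ol
Conditions: dimethyl (1-diazo-2-oxopropyl)phosphonate, K2CO3, MeOH, rt
Reagents that add atoms: dimethyl (1-diazo-2-oxopropyl)phosphonate CC(=O)C(=[N+]=[N-])P(=O)(OC)OC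
Why: Seyferth–Gilbert homologation in the Ohira–Bestmann form adds C5, and non-enolisable hindered aldehydes are good substrates.

**Step 10**
Reactants: 12 (2S,5S)-2-[(R)-2,2-dimethyl-1,3-dioxolan-4-yl]-5-ethynyl-5,6-dimethylhept-6-en-2-ol
Product: 14 (4S,7S)-7-[(R)-2,2-dimethyl-1,3-dioxolan-4-yl]-4-methyl-4-(prop-1-en-2-yl)oct-2-yne-1,7-diol, via dilithium acetylide alkoxide 13 (not isolated)
Conditions: n-BuLi (2.2 equiv), THF, −78 °C; (CH2O)n, −78 °C to rt
Reagents that add atoms: paraformaldehyde (as formaldehyde) C=O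
Why: Hydroxymethylation of a lithium acetylide adds C6, and the tertiary alkoxide is a spectator.

**Step 11**
Reactants: 14 (4S,7S)-7-[(R)-2,2-dimethyl-1,3-dioxolan-4-yl]-4-methyl-4-(prop-1-en-2-yl)oct-2-yne-1,7-diol
Product: 15 (2Z,4S,7S)-7-[(R)-2,2-dimethyl-1,3-dioxolan-4-yl]-3-iodo-4-methyl-4-(prop-1-en-2-yl)oct-2-ene-1,7-diol
Conditions: NaAlH2(OCH2CH2OMe)2 (3.5 equiv), THF, 0 °C to rt; I2, −78 °C
Reagents that add atoms: iodine II
Why: Alkoxide-directed trans-hydroalumination of a propargylic alcohol puts aluminium on C10 and hydrogen on C5, and iodinolysis with retention gives the Z vinyl iodide in which C6 is trans to C9.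

**Step 12**
Reactants: 15 (2Z,4S,7S)-7-[(R)-2,2-dimethyl-1,3-dioxolan-4-yl]-3-iodo-4-methyl-4-(prop-1-en-2-yl)oct-2-ene-1,7-diol
Product: 16 bis(triethylsilyl) ether of 15
Conditions: Et3SiOTf (2.5 equiv), 2,6-lutidine, CH2Cl2, −78 °C to 0 °C
Reagents that add atoms: triethylsilyl trifluoromethanesulfonate CC[Si](CC)(CC)OS(=O)(=O)C(F)(F)F
Why: Silyl triflate silylation covers both the primary and the tertiary hydroxyl, and the ketal survives the buffered cold conditions.

**Step 13**
Reactants: 17 dimethyl 2-methylpentanedioate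
Product: 18 methyl 5-[methoxy(methyl)amino]-2-methyl-5-oxopentanoate
Conditions: MeNHOMe·HCl (1.05 equiv), i-PrMgCl (2.1 equiv), THF, −20 °C
Reagents that add atoms: N,O-dimethylhydroxylamine hydrochloride CNOC.Cl
Why: Weinreb amide formation with the magnesium amide takes the unbranched ester faster than the α-branched one, and the racemic C4 is erased later.

**Step 14**
Reactants: 16 bis(triethylsilyl) ether of 15; 18 methyl 5-[methoxy(methyl)amino]-2-methyl-5-oxopentanoate
Product: 20 methyl (Z)-6-G(TES)-2-methyl-5-oxo-8-(triethylsilyloxy)oct-6-enoate (C2 epimers), via vinyllithium 19 (not isolated)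
Conditions: t-BuLi (2.1 equiv), Et2O, −78 °C; 18, −78 °C to −40 °C
Reagents that add atoms: none
Why: Lithium–iodine exchange with retention of alkene geometry is followed by Weinreb ketone synthesis, where the chelated adduct stops at the ketone and the α-branched methyl ester reacts more slowly.

**Step 15**
Reactants: 20 methyl (Z)-6-G(TES)-2-methyl-5-oxo-8-(triethylsilyloxy)oct-6-enoate
Product: 22 (6S)-6-[(Z)-1-G(TES)-3-(triethylsilyloxy)prop-1-en-1-yl]-3-methyltetrahydro-2H-pyran-2-one (C3 epimers), via hydroxy ester 21 (not isolated)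
Conditions: (R)-1-methyl-3,3-diphenyltetrahydro-1H,3H-pyrrolo[1,2-c][1,3,2]oxazaborole [(R)-Me-CBS, 20 mol %], catecholborane, toluene, −78 °C; MeOH; 1,8-diazabicyclo[5.4.0]undec-7-ene (cat.), toluene, 60 °C
Reagents that add atoms: none
Why: Corey–Bakshi–Shibata reduction tells the branched alkenyl group (large) from the CH2 chain (small) and sets C1 (S) under reagent control, catecholborane at low temperature spares the alkenes, and transesterification closes the δ-lactone.

**Step 16**
Reactants: 22 (6S)-6-[(Z)-1-G(TES)-3-(triethylsilyloxy)prop-1-en-1-yl]-3-methyltetrahydro-2H-pyran-2-one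
Product: 26 methyl (1R,2R)-3-G(OH)-2-(hydroxymethyl)-1-methylcyclohex-3-ene-1-carboxylate, via silyl ketene acetal 23 (not isolated), via trimethylsilyl ester 24 (not isolated), via tetrabutylammonium carboxylate 25 (not isolated)
Conditions: LDA, THF, −78 °C; Me3SiCl–Et3N, −78 °C to rt; toluene, 110 °C; Bu4NF, THF, rt; MeI, rt
Reagents that add atoms: iodomethane CI; chlorotrimethylsilane C[Si](C)(C)Cl (stays only in 23 and 24); tetrabutylammonium fluoride CCCC[N+](CCCC)(CCCC)CCCC.[F-] (cation stays only in 25)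
Why: Ring-contracting Ireland–Claisen rearrangement of a lactone silyl ketene acetal closes ring A, where the ring fixes the ketene acetal geometry and forces a boat transition state, bond formation is suprafacial on the Z allyl unit so that C1 (S) is relayed into C4 (R) and C5 (R) with C6 trans to C18 and the double bond landing at C1=C10, and fluoride then frees the carboxylate and both alcohols before MeI esterifies the carboxylate only.

**Step 17**
Reactants: 26 methyl (1R,2R)-3-G(OH)-2-(hydroxymethyl)-1-methylcyclohex-3-ene-1-carboxylate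
Product: 27 methyl (1R,2R)-3-G(OH)-2-(iodomethyl)-1-methylcyclohex-3-ene-1-carboxylate
Conditions: I2, PPh3, imidazole, CH2Cl2, 0 °C
Reagents that add atoms: iodine II
Why: Appel-type (Garegg–Samuelsson) iodination proceeds by SN2 displacement at the primary C6, and the tertiary C13 alcohol does not form a reactive phosphonium salt at 0 °C.

**Step 18**
Reactants: 27 methyl (1R,2R)-3-G(OH)-2-(iodomethyl)-1-methylcyclohex-3-ene-1-carboxylate
Product: 30 methyl (4R,5R,8R,9S,13S,14R)-13-hydroxy-14,15-(isopropylidenedioxy)halim-1(10)-en-18-oate, via primary C6 radical 28 (not isolated), via tertiary C8 radical 29 (not isolated)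
Conditions: (Me3Si)3SiH (1.3 equiv) and 2,2'-azobis(2-methylpropionitrile) (0.2 equiv) by syringe pump over 8 h, toluene (0.005 M), 90 °C
Reagents that add atoms: none
Why: The tris(trimethylsilyl)silyl radical abstracts iodine from 27 to give the primary C6 radical 28, which adds to the CH2 terminus (C7) of the isopropenyl group to give the tertiary C8 radical 29, and 29 takes hydrogen from the silane and carries the chain, so an electrophilic CH2–I carbon is turned into a nucleophilic radical and joined to an unactivated, electron-rich alkene carbon. The closest known reaction type is the reductive cyclisation of 5-substituted hex-5-enyl radicals, for which 6-endo closure is the established outcome. Ring B closes 6-endo-trig through a chair with C4 equatorial on C5, the C9 methyl axial and the C9 side chain equatorial, whereas 5-exo closure would have to bond to the fully substituted C8 beside quaternary C9 and leave a primary radical, so it loses on both steric and energetic grounds. The new stereocentre C8 is set in the hydrogen transfer, because the lobe of 29 that runs parallel to the axial C9 methyl (alpha face) is shielded, so the bulky silane delivers hydrogen to the beta lobe and C17 ends equatorial and cis to C20, as in the target. The step needs cyclisation to outrun direct reduction of 28 and needs C1=C10 to stay intact, and the slow, highly diluted hydrogen donor, the full substitution at C9 and the fixed proximity of C6 and C7 across the sp2 carbon C10 secure the first need, while 3-exo attack on C1=C10 is reversible and the cyclopropylcarbinyl radical reopens to 28, which secures the second.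

**Step 19**
Reactants: 30 methyl (4R,5R,8R,9S,13S,14R)-13-hydroxy-14,15-(isopropylidenedioxy)halim-1(10)-en-18-oate
Product: 31 methyl (4R,5R,8R,9S,13S,14R)-13,14,15-trihydroxyhalim-1(10)-en-18-oate
Conditions: AcOH–H2O (4:1), 40 °C
Reagents that add atoms: none
Why: Mild acid hydrolysis of the terminal acetonide is too weak to move the trisubstituted C1=C10 double bond or to ionise the tertiary alcohol.

**Step 20**
Reactants: 31 methyl (4R,5R,8R,9S,13S,14R)-13,14,15-trihydroxyhalim-1(10)-en-18-oate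
Product: 32 methyl (4R,5R,8R,9S,13S,14R)-14,15-diacetoxy-13-hydroxyhalim-1(10)-en-18-oate (target)
Conditions: Ac2O, pyridine, rt
Reagents that add atoms: acetic anhydride CC(=O)OC(C)=O
Why: Acetylation without an acyl-transfer catalyst takes the primary C15 and secondary C14 hydroxyls and leaves the tertiary C13 hydroxyl free.

**Compound list**
1 | tert-butyl 2-methyl-3-oxobutanoate | CC(=O)C(C)C(=O)OC(C)(C)C | starting material
2 | but-3-en-2-one | C=CC(C)=O | starting material
3 | tert-butyl (S)-2-acetyl-2-methyl-5-oxohexanoate | CC(=O)[C@](C(=O)OC(C)(C)C)(C)CCC(C)=O | intermediate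
4 | 1-tert-butyl 7-ethyl (2S,5E)-2-acetyl-2,5-dimethylhept-5-enedioate | CC(=O)[C@](C(=O)OC(C)(C)C)(C)CC/C(C)=C/C(=O)OCC | intermediate
5 | 1-tert-butyl 7-ethyl (2S,5E)-2,5-dimethyl-2-(prop-1-en-2-yl)hept-5-enedioate | CC(=C)[C@](C(=O)OC(C)(C)C)(C)CC/C(C)=C/C(=O)OCC | intermediate
6 | (2E,6S)-6-(hydroxymethyl)-3,6,7-trimethylocta-2,7-dien-1-ol | CC(=C)[C@](CO)(C)CC/C(C)=C/CO | intermediate
7 | (S)-2-{2-[(2S,3S)-3-(hydroxymethyl)-2-methyloxiran-2-yl]ethyl}-2,3-dimethylbut-3-en-1-ol | CC(=C)[C@](CO)(C)CC[C@]1(C)O[C@H]1CO | intermediate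
8 | (S)-2-{(S)-3-hydroxy-3-[(R)-oxiran-2-yl]butyl}-2,3-dimethylbut-3-en-1-ol (Payne isomer) | CC(=C)[C@](CO)(C)CC[C@](C)(O)[C@H]1CO1 | intermediate
9 | (2R,3S,6S)-6-(hydroxymethyl)-3,6,7-trimethyloct-7-ene-1,2,3-triol | CC(=C)[C@](CO)(C)CC[C@](C)(O)[C@@H](CO)O | intermediate
10 | (S)-2-{(S)-3-[(R)-2,2-dimethyl-1,3-dioxolan-4-yl]-3-hydroxybutyl}-2,3-dimethylbut-3-en-1-ol | CC(=C)[C@](CO)(C)CC[C@](C)(O)[C@H]1COC(C)(C)O1 | intermediate
11 | (S)-2-{(S)-3-[(R)-2,2-dimethyl-1,3-dioxolan-4-yl]-3-hydroxybutyl}-2,3-dimethylbut-3-enal | CC(=C)[C@](C=O)(C)CC[C@](C)(O)[C@H]1COC(C)(C)O1 | intermediate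
12 | (2S,5S)-2-[(R)-2,2-dimethyl-1,3-dioxolan-4-yl]-5-ethynyl-5,6-dimethylhept-6-en-2-ol | CC(=C)[C@](C#C)(C)CC[C@](C)(O)[C@H]1COC(C)(C)O1 | intermediate
13 | dilithium acetylide alkoxide of 12 | CC(=C)[C@](C#C[Li])(C)CC[C@](C)(O[Li])[C@H]1COC(C)(C)O1 | intermediate
14 | (4S,7S)-7-[(R)-2,2-dimethyl-1,3-dioxolan-4-yl]-4-methyl-4-(prop-1-en-2-yl)oct-2-yne-1,7-diol | CC(=C)[C@](C#CCO)(C)CC[C@](C)(O)[C@H]1COC(C)(C)O1 | intermediate
15 | (2Z,4S,7S)-7-[(R)-2,2-dimethyl-1,3-dioxolan-4-yl]-3-iodo-4-methyl-4-(prop-1-en-2-yl)oct-2-ene-1,7-diol | CC(=C)[C@](/C(I)=C/CO)(C)CC[C@](C)(O)[C@H]1COC(C)(C)O1 | intermediate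
16 | bis(triethylsilyl) ether of 15 | CC(=C)[C@](/C(I)=C/CO[Si](CC)(CC)CC)(C)CC[C@](C)(O[Si](CC)(CC)CC)[C@H]1COC(C)(C)O1 | intermediate
17 | dimethyl 2-methylpentanedioate | COC(=O)CCC(C)C(=O)OC | starting material
18 | methyl 5-[methoxy(methyl)amino]-2-methyl-5-oxopentanoate | CON(C)C(=O)CCC(C)C(=O)OC | intermediate
19 | vinyllithium from 16 (lithium on C10) | CC(=C)[C@](/C([Li])=C/CO[Si](CC)(CC)CC)(C)CC[C@](C)(O[Si](CC)(CC)CC)[C@H]1COC(C)(C)O1 | intermediate
20 | methyl (Z)-6-G(TES)-2-methyl-5-oxo-8-(triethylsilyloxy)oct-6-enoate (C2 epimers) | CC(=C)[C@](/C(C(=O)CCC(C)C(=O)OC)=C/CO[Si](CC)(CC)CC)(C)CC[C@](C)(O[Si](CC)(CC)CC)[C@H]1COC(C)(C)O1 | intermediate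
21 | methyl (5S,6Z)-6-G(TES)-5-hydroxy-2-methyl-8-(triethylsilyloxy)oct-6-enoate (C2 epimers) | CC(=C)[C@](/C([C@@H](O)CCC(C)C(=O)OC)=C/CO[Si](CC)(CC)CC)(C)CC[C@](C)(O[Si](CC)(CC)CC)[C@H]1COC(C)(C)O1 | intermediate
22 | (6S)-6-[(Z)-1-G(TES)-3-(triethylsilyloxy)prop-1-en-1-yl]-3-methyltetrahydro-2H-pyran-2-one (C3 epimers) | CC(=C)[C@](/C([C@@H]2CCC(C)C(=O)O2)=C/CO[Si](CC)(CC)CC)(C)CC[C@](C)(O[Si](CC)(CC)CC)[C@H]1COC(C)(C)O1 | intermediate
23 | (2S)-2-[(Z)-1-G(TES)-3-(triethylsilyloxy)prop-1-en-1-yl]-5-methyl-6-(trimethylsilyloxy)-3,4-dihydro-2H-pyran | CC(=C)[C@](/C([C@@H]2CCC(C)=C(O[Si](C)(C)C)O2)=C/CO[Si](CC)(CC)CC)(C)CC[C@](C)(O[Si](CC)(CC)CC)[C@H]1COC(C)(C)O1 | intermediate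
24 | trimethylsilyl (1R,2R)-3-G(TES)-1-methyl-2-[(triethylsilyloxy)methyl]cyclohex-3-ene-1-carboxylate | C[Si](C)(C)OC(=O)[C@]1(C)CCC=C([C@@](C(C)=C)(C)CC[C@](C)(O[Si](CC)(CC)CC)[C@H]2COC(C)(C)O2)[C@H]1CO[Si](CC)(CC)CC | intermediate
25 | tetrabutylammonium (1R,2R)-3-G(OH)-2-(hydroxymethyl)-1-methylcyclohex-3-ene-1-carboxylate | CCCC[N+](CCCC)(CCCC)CCCC.[O-]C(=O)[C@]1(C)CCC=C([C@@](C(C)=C)(C)CC[C@](C)(O)[C@H]2COC(C)(C)O2)[C@H]1CO | intermediate
26 | methyl (1R,2R)-3-G(OH)-2-(hydroxymethyl)-1-methylcyclohex-3-ene-1-carboxylate | COC(=O)[C@]1(C)CCC=C([C@@](C(C)=C)(C)CC[C@](C)(O)[C@H]2COC(C)(C)O2)[C@H]1CO | intermediate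
27 | methyl (1R,2R)-3-G(OH)-2-(iodomethyl)-1-methylcyclohex-3-ene-1-carboxylate | COC(=O)[C@]1(C)CCC=C([C@@](C(C)=C)(C)CC[C@](C)(O)[C@H]2COC(C)(C)O2)[C@H]1CI | intermediate
28 | primary C6 radical from 27 | COC(=O)[C@]1(C)CCC=C([C@@](C(C)=C)(C)CC[C@](C)(O)[C@H]2COC(C)(C)O2)[C@H]1[CH2] | intermediate
29 | tertiary C8 radical (ring B closed) | COC(=O)[C@]1(C)CCC=C2[C@H]1CC[C](C)[C@]2(C)CC[C@](C)(O)[C@H]3COC(C)(C)O3 | intermediate
30 | methyl (4R,5R,8R,9S,13S,14R)-13-hydroxy-14,15-(isopropylidenedioxy)halim-1(10)-en-18-oate | COC(=O)[C@]1(C)CCC=C2[C@H]1CC[C@@H](C)[C@]2(C)CC[C@](C)(O)[C@H]3COC(C)(C)O3 | intermediate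
31 | methyl (4R,5R,8R,9S,13S,14R)-13,14,15-trihydroxyhalim-1(10)-en-18-oate | COC(=O)[C@]1(C)CCC=C2[C@H]1CC[C@@H](C)[C@]2(C)CC[C@](C)(O)[C@@H](CO)O | intermediate
32 | methyl (4R,5R,8R,9S,13S,14R)-14,15-diacetoxy-13-hydroxyhalim-1(10)-en-18-oate | COC(=O)[C@]1(C)CCC=C2[C@H]1CC[C@@H](C)[C@]2(C)CC[C@](C)(O)[C@@H](COC(C)=O)OC(C)=O | target

**Step count**
Total step count: 20. Longest linear sequence: 19 (steps 1–12 and 14–20).

**Steps most likely to fail**

*Step 18.* Hydrogen transfer to the primary radical may come before ring closure, or the facial selectivity of the last hydrogen transfer at C8 may be poor.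
- The fallback sets out from 26 and comes back at 30.
- Alcohol 26 is oxidised with Dess–Martin periodinane to the C6 aldehyde F1.
- F1 is used at once and closed at the same C6–C7 bond by a type-two carbonyl-ene reaction (Me2AlCl, CH2Cl2, −78 °C), giving the 6-hydroxy-8(17)-methylene decalin F2.
- The secondary alcohol is removed by Barton–McCombie deoxygenation. 1,1'-Thiocarbonyldiimidazole gives the imidazolylthiocarbonate F3, and Bu3SnH with 2,2'-azobis(2-methylpropionitrile) gives the 8(17)-methylene decalin F4.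
- The 1,1-disubstituted double bond alone is hydrogenated with RhCl(PPh3)3 and H2, from the face opposite the axial C9 methyl, to give 30.

*Step 16.* The rearrangement may be sluggish in the crowded boat transition state, so the silyl ketene acetal may decompose first.
- The fallback sets out from 22 and comes back at 26.
- Lactone 22 is reduced (i-Bu2AlH, −78 °C) to the lactol F5.
- F5 is dehydrated (MsCl, Et3N) to the cyclic enol ether F6.
- F6 undergoes a neutral allyl vinyl ether Claisen rearrangement (toluene, sealed tube, 180 °C). It passes through the same boat with the same chirality transfer, but C18 carries only hydrogen in place of the silyloxy group. The product is the ring A aldehyde F7.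
- Pinnick oxidation (NaClO2, NaH2PO4, 2-methylbut-2-ene) gives the ring A acid F8.
- Bu4NF followed by MeI converts F8 into 26.

*Step 14.* Acylation of the hindered vinyllithium may be slow, with competing attack on the methyl ester or protonation.
- The fallback sets out from 16 and 18 and comes back at 20.
- Weinreb amide 18 is reduced (i-Bu2AlH, −78 °C) to the aldehyde ester F9.
- F9 is joined to 16 by Nozaki–Hiyama–Kishi coupling (CrCl2, NiCl2 cat., DMSO), which tolerates the ester and gives the C1-epimeric allylic alcohols F10.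
- Dess–Martin oxidation of F10 gives 20.

**Further compounds**
F1 | step 18 | methyl (1R,2R)-3-G(OH)-2-formyl-1-methylcyclohex-3-ene-1-carboxylate | COC(=O)[C@]1(C)CCC=C([C@@](C(C)=C)(C)CC[C@](C)(O)[C@H]2COC(C)(C)O2)[C@H]1C=O
F2 | step 18 | methyl 6,13-dihydroxy-14,15-(isopropylidenedioxy)halima-1(10),8(17)-dien-18-oate (C6 epimers) | COC(=O)[C@]1(C)CCC=C2[C@H]1C(O)CC(=C)[C@]2(C)CC[C@](C)(O)[C@H]3COC(C)(C)O3
F3 | step 18 | 6-O-(imidazol-1-ylthiocarbonyl) derivative of F2 | COC(=O)[C@]1(C)CCC=C2[C@H]1C(OC(=S)n4ccnc4)CC(=C)[C@]2(C)CC[C@](C)(O)[C@H]3COC(C)(C)O3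
F4 | step 18 | methyl 13-hydroxy-14,15-(isopropylidenedioxy)halima-1(10),8(17)-dien-18-oate | COC(=O)[C@]1(C)CCC=C2[C@H]1CCC(=C)[C@]2(C)CC[C@](C)(O)[C@H]3COC(C)(C)O3
F5 | step 16 | (6S)-6-[(Z)-1-G(TES)-3-(triethylsilyloxy)prop-1-en-1-yl]-3-methyltetrahydro-2H-pyran-2-ol | CC(=C)[C@](/C([C@@H]2CCC(C)C(O)O2)=C/CO[Si](CC)(CC)CC)(C)CC[C@](C)(O[Si](CC)(CC)CC)[C@H]1COC(C)(C)O1
F6 | step 16 | (2S)-2-[(Z)-1-G(TES)-3-(triethylsilyloxy)prop-1-en-1-yl]-5-methyl-3,4-dihydro-2H-pyran | CC(=C)[C@](/C([C@@H]2CCC(C)=CO2)=C/CO[Si](CC)(CC)CC)(C)CC[C@](C)(O[Si](CC)(CC)CC)[C@H]1COC(C)(C)O1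
F7 | step 16 | (1R,2R)-3-G(TES)-1-methyl-2-[(triethylsilyloxy)methyl]cyclohex-3-ene-1-carbaldehyde | O=C[C@]1(C)CCC=C([C@@](C(C)=C)(C)CC[C@](C)(O[Si](CC)(CC)CC)[C@H]2COC(C)(C)O2)[C@H]1CO[Si](CC)(CC)CC
F8 | step 16 | (1R,2R)-3-G(TES)-1-methyl-2-[(triethylsilyloxy)methyl]cyclohex-3-ene-1-carboxylic acid | OC(=O)[C@]1(C)CCC=C([C@@](C(C)=C)(C)CC[C@](C)(O[Si](CC)(CC)CC)[C@H]2COC(C)(C)O2)[C@H]1CO[Si](CC)(CC)CC
F9 | step 14 | methyl 2-methyl-5-oxopentanoate | COC(=O)C(C)CCC=O
F10 | step 14 | methyl (Z)-6-G(TES)-5-hydroxy-2-methyl-8-(triethylsilyloxy)oct-6-enoate (C5 and C2 epimers) | CC(=C)[C@](/C(C(O)CCC(C)C(=O)OC)=C/CO[Si](CC)(CC)CC)(C)CC[C@](C)(O[Si](CC)(CC)CC)[C@H]1COC(C)(C)O1
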